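**Retrosynthetic overview**
1. Target ⇐ Sharpless epoxidation of the (13E)-allylic alcohol; side chain ⇐ Horner–Wadsworth–Emmons reaction on a C13 methyl ketone; C8=CH2 ⇐ methylenation of a C8 ketone.
2. cis-Decalin triad ⇐ ester-directed hydrogenation of a Δ5 alkene (H-5 β), after deconjugative methylation of the Δ4-19-ester (C4 quaternary, CH3 trans to C20).
3. Ring A ⇐ [4+2] cycloaddition of the diene C3=C4–C5=C10, held in a 2H-thiopyran fused to ring B (sulfur joins C3 and C20), with CH2=C(SO2Ph)2 as the C1–C2 ethylene equivalent; Raney Ni then turns the S–CH2 bridge into the C20 methyl and C3H2, and Na(Hg) removes the sulfones.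
4. Enabling feature: C20 (angular CH3 on quaternary C10) and C3 are heteroatom-free sp3 carbons, 1,5-related through C10–C5–C4. One sulfur atom therefore closes a six-membered ring (S, C20, C10, C5, C4, C3) that locks the otherwise (Z)-methyl-hindered diene s-cis and is erased by hydrogenolysis.
5. Ring order: ring B (from a 4-silyloxycyclohexenone, C9 by anti cuprate addition) → temporary thiopyran ring → ring A (key step) → thiopyran cleaved → epoxide last.

Key step: step 5

Remark on the structure: the SMILES is read as a labdane with a cis-fused decalin (H-5, CH3-20 and CO2Me-19 on the same, β face; C9 side chain β; epoxide 13R,14R); labdane numbering is used in the names.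
Assumption: enantiopure (R)-4-(tert-butyldimethylsilyloxy)cyclohex-2-en-1-one (1) is taken as a catalogue compound.

**Route**

Step 1
Reactants: 1 (R)-4-(tert-butyldimethylsilyloxy)cyclohex-2-en-1-one; 2 2-(2-bromoethyl)-2-methyl-1,3-dioxolane
Product: 5 (3R,4R)-4-(tert-butyldimethylsilyloxy)-2-[(dimethylamino)methyl]-3-[2-(2-methyl-1,3-dioxolan-2-yl)ethyl]cyclohexan-1-one (Mannich base; 3,4-trans; C-2 epimers), via Grignard reagent 3 (not isolated), via magnesium enolate 4 (not isolated)
Conditions: 2, Mg, THF, 25 °C; CuBr·SMe2 (10 mol %), THF, −78 °C, add 1; then CH2=NMe2+ I− (Eschenmoser's salt), −78 °C → rt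
Reagents that add atoms: Eschenmoser's salt (N,N-dimethylmethyleneiminium iodide), C=[N+](C)C.[I-]
Why: Copper-catalysed conjugate addition of the Grignard reagent should occur anti to the allylic silyloxy group and so set C9 trans to O-8, and the regiodefined magnesium enolate is then aminomethylated at C10 (Mannich reaction), the C10 configuration being irrelevant because this carbon becomes sp2.

Step 2
Reactants: 5 Mannich base
Product: 6 methyl 2-{4-(tert-butyldimethylsilyloxy)-2-[(dimethylamino)methyl]-3-[2-(2-methyl-1,3-dioxolan-2-yl)ethyl]cyclohexylidene}acetate (configuration as in 5; E/Z mixture)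
Conditions: Me3SiCH2CO2Me, LiN(iPr)2, THF, −78 °C; then 5, −78 °C → rt
Reagents that add atoms: methyl (trimethylsilyl)acetate, COC(=O)C[Si](C)(C)C
Why: Peterson olefination, in which the α-silyl ester enolate adds to the ketone and the β-silyl alkoxide eliminates in situ to the exocyclic enoate (C4=C5) without touching amine, ketal or silyl ether; no stereocentre is formed and the alkene geometry is inconsequential.

Step 3
Reactants: 6 amino enoate
Product: 9 methyl 2-{2-[(acetylsulfanyl)methyl]-4-(tert-butyldimethylsilyloxy)-3-[2-(2-methyl-1,3-dioxolan-2-yl)ethyl]cyclohex-1-en-1-yl}acetate (3,4-trans), via trimethylammonium iodide 7 (not isolated), via dienoate 8 (not isolated)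
Conditions: MeI, MeCN, rt, excess MeI removed in vacuo; DBU, MeCN, 0 °C; then AcSH, 0 °C → rt
Reagents that add atoms: thioacetic acid, CC(=O)S
Why: Quaternisation makes NMe3 a leaving group and vinylogous E1cB elimination through the C10 dienolate gives dienoate 8; 1,6-conjugate (thia-Michael) addition of thioacetate to the terminal CH2, followed by kinetic α-protonation, should place the double bond at C5=C10 and leave the CH2CO2Me group needed next; no stereocentre is formed.

Step 4
Reactants: 9 allylic thioacetate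
Product: 12 methyl 7-(tert-butyldimethylsilyloxy)-8-[2-(2-methyl-1,3-dioxolan-2-yl)ethyl]-5,6,7,8-tetrahydro-1H-isothiochromene-4-carboxylate (7,8-trans; the 2H-thiopyran diene), via allylic thiol 10 (not isolated), via enamino ester 11 (not isolated)
Conditions: Me2NH (2 M in THF, 1.2 equiv), then t-BuOCH(NMe2)2 (Bredereck's reagent, 3 equiv), toluene, rt → 85 °C, degassed, acid-free glassware
Reagents that add atoms: Bredereck's reagent (tert-butoxybis(dimethylamino)methane), CC(C)(C)OC(N(C)C)N(C)C
Why: Aminolysis frees the allylic thiol, the C4 methylene (allylic and α to the ester) condenses with the formamide acetal to the enamino ester, and intramolecular addition–elimination of the thiol with loss of Me2NH closes the S–C3 bond, so the C3=C4 and C5=C10 double bonds of the 2H-thiopyran are fixed by construction; no stereocentre is formed.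

Step 5
Reactants: 12 2H-thiopyran diene; 13 1,1-bis(phenylsulfonyl)ethylene
Product: 14 methyl 3,20-epithio-2,2-bis(phenylsulfonyl)-8α-(tert-butyldimethylsilyloxy)-13,13-(ethylenedioxy)-14,15,17,18-tetranorlabd-4-en-19-oate (2-thiabicyclo[2.2.2]oct-5-ene cycloadduct; sulfur bridge on the β face)
Conditions: 13 (1.3 equiv), toluene, BHT (cat.), solid K2CO3 (trace), 60–80 °C, dark
Reagents that add atoms: none
Why: The 2H-thiopyran holds the diene C3=C4–C5=C10 s-cis and should react with the doubly activated alkene of 13 in a polarised, asynchronous [4+2] cycloaddition in which C10 (δ to the sulfur donor) bonds to the CH2 carbon (C1) and the sulfur-bearing terminus C3 bonds to the C(SO2Ph)2 carbon (C2). The closest known reaction type is the Diels–Alder reaction of 2H-thiopyrans with electron-poor alkenes, whose adducts are desulfurised with Raney Ni so that the thiopyran acts as the equivalent of a (Z)-substituted diene. Ring A (C1–C2–C3–C4–C5–C10) closes by suprafacial [4+2] cycloaddition, first as the carbocyclic bridge of a 2-thiabicyclo[2.2.2]oct-5-ene. The new quaternary stereocentre C10 is controlled by C9: A(1,2) strain with the C20H2–S substituent holds the C9 side chain pseudoaxial on the β face, so the dienophile should bond to C10 from the α face (C1 trans to C11, C20 cis to C11); the C3 bridgehead follows from the bridged geometry and is erased later. The step needs π-facial selectivity and reactivity at a fully substituted terminus, the first secured by C9 and the second by tying the terminal methyl back into the ring; regio- and endo/exo-selectivity are not critical, because C2 carries two identical sulfonyl groups and either regioisomer would converge after desulfonylation.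

Step 6
Reactants: 14 cycloadduct
Product: 15 methyl 2,2-bis(phenylsulfonyl)-8α-(tert-butyldimethylsilyloxy)-13,13-(ethylenedioxy)-14,15,17,18-tetranorlabd-4-en-19-oate (10β-CH3)
Conditions: Raney Ni (W-2, aged in acetone, excess), THF/EtOH, rt → 50 °C
Reagents that add atoms: none
Why: Raney Ni hydrogenolysis of both C–S bonds (desulfurisation) converts the bridge into the C20 methyl on C10 and a CH2 at C3, which removes the C3 stereocentre and leaves quaternary C10 untouched; the tetrasubstituted enoate, sulfones, ketal and silyl ether should persist on the aged catalyst.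

Step 7
Reactants: 15 geminal disulfone
Product: 16 methyl 8α-(tert-butyldimethylsilyloxy)-13,13-(ethylenedioxy)-14,15,17,18-tetranorlabd-4-en-19-oate
Conditions: Na(Hg) (6 %), Na2HPO4, MeOH/THF, −20 °C → 0 °C
Reagents that add atoms: none
Why: Reductive desulfonylation with sodium amalgam cleaves both C–SO2Ph bonds by electron transfer and protonation to leave C2 as CH2 (no β-sulfur leaving group remains in the molecule), while the hindered tetrasubstituted enoate is expected to be reduced much more slowly; no stereocentre is formed.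

Step 8
Reactants: 16 Δ4-enoate
Product: 18 methyl 8α-(tert-butyldimethylsilyloxy)-13,13-(ethylenedioxy)-14,15,17-trinorlabd-5-en-19-oate (4α-CH3, 4β-CO2Me), via lithium dienolate 17 (not isolated)
Conditions: LiN(iPr)2 (1.3 equiv), HMPA, THF, −78 °C; MeI, −78 → −20 °C
Reagents that add atoms: iodomethane, CI
Why: Deconjugative α-alkylation: γ-deprotonation (only C6–H is available, C10 being quaternary) gives the extended dienolate, which should be methylated at C4 from the α face, anti to the pseudoaxial C20 methyl that is 1,3 to C4, so CH3 ends α and CO2Me β while the double bond moves to C5=C6.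

Step 9
Reactants: 18 Δ5-ester
Product: 19 methyl 8α-(tert-butyldimethylsilyloxy)-13,13-(ethylenedioxy)-14,15,17-trinor-5β-labdan-19-oate (cis-fused)
Conditions: H2 (1–4 atm), [Ir(cod)(PCy3)(py)]PF6 (10 mol %), CH2Cl2, rt
Reagents that add atoms: none
Why: Ester-directed homogeneous hydrogenation: the β-oriented C19 carbonyl should bind the cationic iridium centre and deliver H2 to the β face of the hindered C5=C6 bond, setting H-5 cis to C20 and CO2Me (cis ring fusion), the opposite of the α-face addition expected from an undirected heterogeneous catalyst.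

Step 10
Reactants: 19 cis-fused silyl ether ketal
Product: 20 methyl 8α-hydroxy-13-oxo-14,15,17-trinor-5β-labdan-19-oate
Conditions: 1 M HCl (aq), THF, rt
Reagents that add atoms: water, O
Why: Acid-catalysed hydrolysis cleaves the dioxolane and the secondary silyl ether in one operation while the hindered tertiary methyl ester and all stereocentres are unaffected; the product may sit partly as its six-membered hemiketal, which reacts through the open form.

Step 11
Reactants: 20 hydroxy ketone
Product: 21 19-methyl 15-ethyl (13E)-8α-hydroxy-17-nor-5β-labd-13-ene-15,19-dioate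
Conditions: (EtO)2P(O)CH2CO2Et, NaH, THF, 0 → 50 °C
Reagents that add atoms: triethyl phosphonoacetate, CCOC(=O)CP(=O)(OCC)OCC
Why: Horner–Wadsworth–Emmons olefination of the methyl ketone should give mainly the (E)-trisubstituted enoate (C12 trans to the ester), the minor Z isomer being removed by chromatography; the free secondary alcohol is not acidic enough to quench the phosphonate anion.

Step 12
Reactants: 21 hydroxy enoate
Product: 22 19-methyl 15-ethyl (13E)-8-oxo-17-nor-5β-labd-13-ene-15,19-dioate
Conditions: Dess–Martin periodinane, CH2Cl2, rt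
Reagents that add atoms: none
Why: Dess–Martin oxidation converts the secondary C8 alcohol into the ketone under non-basic conditions, so the adjacent C9 stereocentre should not epimerise.

Step 13
Reactants: 22 keto enoate
Product: 23 19-methyl 15-ethyl (13E)-5β-labda-8(17),13-diene-15,19-dioate
Conditions: Zn, CH2Br2, TiCl4, THF/CH2Cl2, 0 °C → rt
Reagents that add atoms: dibromomethane, BrCBr
Why: Takai–Lombardo methylenation is non-basic and selective for ketones over esters, so the C8 ketone should become the exocyclic methylene without epimerisation at C9 or attack on the two esters.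

Step 14
Reactants: 23 diene diester
Product: 24 methyl (13E)-15-hydroxy-5β-labda-8(17),13-dien-19-oate
Conditions: iBu2AlH (2.3 equiv), CH2Cl2, −78 °C; aqueous potassium sodium tartrate work-up
Reagents that add atoms: none
Why: iBu2AlH reduces the unhindered conjugated ethyl ester to the allylic alcohol at −78 °C (1,2-reduction), whereas the neopentyl, fully substituted C19 methyl ester should react far more slowly; the alkene geometry is retained.

Step 15
Reactants: 24 allylic alcohol
Product: 25 methyl (13R,14R)-13,14-epoxy-15-hydroxy-5β-labd-8(17)-en-19-oate (target CNP0175926.1)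
Conditions: Ti(OiPr)4 (10 mol %), D-(−)-diethyl tartrate (12 mol %), t-BuOOH, 4 Å molecular sieves, CH2Cl2, −20 °C
Reagents that add atoms: tert-butyl hydroperoxide, CC(C)(C)OO
Why: Sharpless asymmetric epoxidation is specific for the allylic alcohol (the exocyclic alkene is untouched) and with D-(−)-diethyl tartrate should deliver oxygen to the face of the (E)-alkene that gives the (13R,14R)-epoxy alcohol under reagent control.

**Compound list**
1 | (R)-4-(tert-butyldimethylsilyloxy)cyclohex-2-en-1-one | O=C1C=C[C@H](O[Si](C)(C)C(C)(C)C)CC1 | starting material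
2 | 2-(2-bromoethyl)-2-methyl-1,3-dioxolane | BrCCC1(C)OCCO1 | starting material
3 | [2-(2-methyl-1,3-dioxolan-2-yl)ethyl]magnesium bromide | Br[Mg]CCC1(C)OCCO1 | intermediate (not isolated)
4 | bromomagnesium enolate of the 3,4-trans conjugate adduct | CC(C)(C)[Si](C)(C)O[C@@H]1CCC(O[Mg]Br)=C[C@H]1CCC1(C)OCCO1 | intermediate (not isolated)
5 | (3R,4R)-4-(tert-butyldimethylsilyloxy)-2-[(dimethylamino)methyl]-3-[2-(2-methyl-1,3-dioxolan-2-yl)ethyl]cyclohexan-1-one (C-2 epimers) | CC(C)(C)[Si](C)(C)O[C@@H]1CCC(=O)C(CN(C)C)[C@H]1CCC1(C)OCCO1 | intermediate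
6 | methyl 2-{4-(tert-butyldimethylsilyloxy)-2-[(dimethylamino)methyl]-3-[2-(2-methyl-1,3-dioxolan-2-yl)ethyl]cyclohexylidene}acetate (E/Z mixture) | CC(C)(C)[Si](C)(C)O[C@@H]1CCC(=CC(=O)OC)C(CN(C)C)[C@H]1CCC1(C)OCCO1 | intermediate
7 | trimethylammonium iodide of 6 | CC(C)(C)[Si](C)(C)O[C@@H]1CCC(=CC(=O)OC)C(C[N+](C)(C)C)[C@H]1CCC1(C)OCCO1.[I-] | intermediate (not isolated)
8 | methyl 2-{4-(tert-butyldimethylsilyloxy)-2-methylidene-3-[2-(2-methyl-1,3-dioxolan-2-yl)ethyl]cyclohexylidene}acetate (dienoate) | CC(C)(C)[Si](C)(C)O[C@@H]1CCC(=CC(=O)OC)C(=C)[C@H]1CCC1(C)OCCO1 | intermediate (not isolated)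
9 | methyl 2-{2-[(acetylsulfanyl)methyl]-4-(tert-butyldimethylsilyloxy)-3-[2-(2-methyl-1,3-dioxolan-2-yl)ethyl]cyclohex-1-en-1-yl}acetate | CC(C)(C)[Si](C)(C)O[C@@H]1CCC(CC(=O)OC)=C(CSC(C)=O)[C@H]1CCC1(C)OCCO1 | intermediate
10 | the corresponding allylic thiol | CC(C)(C)[Si](C)(C)O[C@@H]1CCC(CC(=O)OC)=C(CS)[C@H]1CCC1(C)OCCO1 | intermediate (not isolated)
11 | methyl 3-(dimethylamino)-2-{…2-(sulfanylmethyl)cyclohex-1-en-1-yl}acrylate (enamino ester) | CC(C)(C)[Si](C)(C)O[C@@H]1CCC(C(=CN(C)C)C(=O)OC)=C(CS)[C@H]1CCC1(C)OCCO1 | intermediate (not isolated)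
12 | methyl 7-(tert-butyldimethylsilyloxy)-8-[2-(2-methyl-1,3-dioxolan-2-yl)ethyl]-5,6,7,8-tetrahydro-1H-isothiochromene-4-carboxylate (7,8-trans) | CC(C)(C)[Si](C)(C)O[C@@H]1CCC2=C(CSC=C2C(=O)OC)[C@H]1CCC1(C)OCCO1 | intermediate
13 | 1,1-bis(phenylsulfonyl)ethylene | C=C(S(=O)(=O)c1ccccc1)S(=O)(=O)c1ccccc1 | starting material
14 | 3,20-epithio cycloadduct (2-thiabicyclo[2.2.2]oct-5-ene; 2,2-bis(phenylsulfonyl); Δ4-19-oate) | CC(C)(C)[Si](C)(C)O[C@@H]1CCC2=C(C(=O)OC)[C@H]3SC[C@@]2(CC3(S(=O)(=O)c4ccccc4)S(=O)(=O)c4ccccc4)[C@H]1CCC1(C)OCCO1 | intermediate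
15 | methyl 2,2-bis(phenylsulfonyl)-8α-(tert-butyldimethylsilyloxy)-13,13-(ethylenedioxy)-14,15,17,18-tetranorlabd-4-en-19-oate | CC(C)(C)[Si](C)(C)O[C@@H]1CCC2=C(C(=O)OC)CC(S(=O)(=O)c3ccccc3)(S(=O)(=O)c3ccccc3)C[C@]2(C)[C@H]1CCC1(C)OCCO1 | intermediate
16 | methyl 8α-(tert-butyldimethylsilyloxy)-13,13-(ethylenedioxy)-14,15,17,18-tetranorlabd-4-en-19-oate | CC(C)(C)[Si](C)(C)O[C@@H]1CCC2=C(C(=O)OC)CCC[C@]2(C)[C@H]1CCC1(C)OCCO1 | intermediate
17 | lithium dienolate of 16 (C19 enolate, C5=C6) | [Li+].CC(C)(C)[Si](C)(C)O[C@@H]1CC=C2C(=C([O-])OC)CCC[C@]2(C)[C@H]1CCC1(C)OCCO1 | intermediate (not isolated)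
18 | methyl 8α-(tert-butyldimethylsilyloxy)-13,13-(ethylenedioxy)-14,15,17-trinorlabd-5-en-19-oate | CC(C)(C)[Si](C)(C)O[C@@H]1CC=C2[C@](C)(CCC[C@]2(C)C(=O)OC)[C@H]1CCC1(C)OCCO1 | intermediate
19 | methyl 8α-(tert-butyldimethylsilyloxy)-13,13-(ethylenedioxy)-14,15,17-trinor-5β-labdan-19-oate | CC(C)(C)[Si](C)(C)O[C@@H]1CC[C@H]2[C@](C)(CCC[C@]2(C)C(=O)OC)[C@H]1CCC1(C)OCCO1 | intermediate
20 | methyl 8α-hydroxy-13-oxo-14,15,17-trinor-5β-labdan-19-oate | O[C@@H]1CC[C@H]2[C@](C)(CCC[C@]2(C)C(=O)OC)[C@H]1CCC(C)=O | intermediate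
21 | 19-methyl 15-ethyl (13E)-8α-hydroxy-17-nor-5β-labd-13-ene-15,19-dioate | O[C@@H]1CC[C@H]2[C@](C)(CCC[C@]2(C)C(=O)OC)[C@H]1CC/C(C)=C/C(=O)OCC | intermediate
22 | 19-methyl 15-ethyl (13E)-8-oxo-17-nor-5β-labd-13-ene-15,19-dioate | O=C1CC[C@H]2[C@](C)(CCC[C@]2(C)C(=O)OC)[C@H]1CC/C(C)=C/C(=O)OCC | intermediate
23 | 19-methyl 15-ethyl (13E)-5β-labda-8(17),13-diene-15,19-dioate | C=C1CC[C@H]2[C@](C)(CCC[C@]2(C)C(=O)OC)[C@H]1CC/C(C)=C/C(=O)OCC | intermediate
24 | methyl (13E)-15-hydroxy-5β-labda-8(17),13-dien-19-oate | C=C1CC[C@H]2[C@](C)(CCC[C@]2(C)C(=O)OC)[C@H]1CC/C(C)=C/CO | intermediate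
25 | methyl (13R,14R)-13,14-epoxy-15-hydroxy-5β-labd-8(17)-en-19-oate | C=C1CC[C@H]2[C@](C)(CCC[C@]2(C)C(=O)OC)[C@H]1CC[C@@]1(C)O[C@@H]1CO | target

**Totals and risks**
Total step count: 15. Longest linear sequence: 15 steps (from 1).

Steps most likely to fail:

1. Step 5 (key cycloaddition). Bond formation at the fully substituted terminus of a push–pull diene may be slow, the ring-fusion double bond may migrate before cycloaddition, and facial control may erode because the silyloxy group can sit axial and 1,3 to C10 on the attacked face. Fallback, intramolecular delivery through a temporary silicon tether on O-8: from 12, Bu4NF (THF, 0 °C) would give the dienol F4. Chloro(dimethyl)vinylsilane and imidazole would give the vinylsilyl ether F5. Heating (toluene, 170 °C, sealed tube, BHT) would effect the intramolecular Diels–Alder reaction, which can only deliver C1 to the α face of C10, where O-8 lies, giving the siloxane-bridged cycloadduct F6. Raney Ni would give the desulfurised siloxane F7. Bu4NF in DMF at 75 °C would cleave Si–O and the C1–Si bond (protodesilylation) to the hydroxy enoate F8. TBSCl and imidazole would then return 16.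

2. Step 4 (thiopyran annulation). The basic medium may reverse the 1,6-addition (loss of thiolate, polymerisation of the dienoate), ring closure may stay incomplete, or the diene may isomerise. Fallback, C4–C5 bond by aldol condensation and the second double bond by Pummerer chemistry: from 5, heating with methyl 3-mercaptopropanoate (toluene, 80 °C; amine–thiol exchange by elimination–addition) would give the β-keto sulfide F1. NaOMe in MeOH would close the ring by intramolecular aldol condensation to the dihydrothiopyran enoate F2. mCPBA (1 equiv, −78 °C) would give the sulfoxide F3. (CF3CO)2O with 2,6-lutidine, then Et3N (Pummerer-type dehydration through the vinylogous thionium ion, proton loss at C10), would return 12. Proton loss at C6 instead is the known weakness of this variant.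

3. Step 9 (directed hydrogenation). The ester may bind iridium too weakly for delivery to the β face, which is flanked by two pseudoaxial groups, so that no reaction or α-face addition (trans fusion) results. Fallback, a stronger directing group at another oxidation level: from 18, LiAlH4 (THF, 0 °C) would give the homoallylic alcohol F9. Hydroxyl-directed hydrogenation with the same iridium complex would give the cis-fused alcohol F10. Dess–Martin oxidation would give the aldehyde F11. I2 and KOH in MeOH (oxidative esterification) would return 19.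

Further compounds
F1 | step 4 | methyl 3-({[3-(tert-butyldimethylsilyloxy)-6-oxo-2-[2-(2-methyl-1,3-dioxolan-2-yl)ethyl]cyclohexyl]methyl}sulfanyl)propanoate (β-keto sulfide) | CC(C)(C)[Si](C)(C)O[C@@H]1CCC(=O)C(CSCCC(=O)OC)[C@H]1CCC1(C)OCCO1
F2 | step 4 | methyl 7-(tert-butyldimethylsilyloxy)-8-[2-(2-methyl-1,3-dioxolan-2-yl)ethyl]-3,5,6,7,8,8a-hexahydro-1H-isothiochromene-4-carboxylate (dihydrothiopyran enoate) | CC(C)(C)[Si](C)(C)O[C@@H]1CCC2=C(C(=O)OC)CSCC2[C@H]1CCC1(C)OCCO1
F3 | step 4 | S-oxide of F2 (sulfoxide) | CC(C)(C)[Si](C)(C)O[C@@H]1CCC2=C(C(=O)OC)CS(=O)CC2[C@H]1CCC1(C)OCCO1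
F4 | step 5 | methyl 7-hydroxy-8-[2-(2-methyl-1,3-dioxolan-2-yl)ethyl]-5,6,7,8-tetrahydro-1H-isothiochromene-4-carboxylate (dienol) | O[C@@H]1CCC2=C(CSC=C2C(=O)OC)[C@H]1CCC1(C)OCCO1
F5 | step 5 | dimethyl(vinyl)silyl ether of F4 | C=C[Si](C)(C)O[C@@H]1CCC2=C(CSC=C2C(=O)OC)[C@H]1CCC1(C)OCCO1
F6 | step 5 | siloxane-bridged 3,20-epithio cycloadduct (C1–SiMe2–O–C8; C-1 configuration fixed by the tether, not specified) | C[Si]1(C)O[C@@H]2CCC3=C(C(=O)OC)[C@H]4SC[C@@]3(C1C4)[C@H]2CCC1(C)OCCO1
F7 | step 5 | desulfurised siloxane (C1–SiMe2–O–C8, 10β-CH3, Δ4-19-oate) | C[Si]1(C)O[C@@H]2CCC3=C(C(=O)OC)CCC1[C@]3(C)[C@H]2CCC1(C)OCCO1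
F8 | step 5 | methyl 8α-hydroxy-13,13-(ethylenedioxy)-14,15,17,18-tetranorlabd-4-en-19-oate | O[C@@H]1CCC2=C(C(=O)OC)CCC[C@]2(C)[C@H]1CCC1(C)OCCO1
F9 | step 9 | 8α-(tert-butyldimethylsilyloxy)-13,13-(ethylenedioxy)-14,15,17-trinorlabd-5-en-19-ol | CC(C)(C)[Si](C)(C)O[C@@H]1CC=C2[C@](C)(CCC[C@]2(C)CO)[C@H]1CCC1(C)OCCO1
F10 | step 9 | 8α-(tert-butyldimethylsilyloxy)-13,13-(ethylenedioxy)-14,15,17-trinor-5β-labdan-19-ol | CC(C)(C)[Si](C)(C)O[C@@H]1CC[C@H]2[C@](C)(CCC[C@]2(C)CO)[C@H]1CCC1(C)OCCO1
F11 | step 9 | 8α-(tert-butyldimethylsilyloxy)-13,13-(ethylenedioxy)-14,15,17-trinor-5β-labdan-19-al | CC(C)(C)[Si](C)(C)O[C@@H]1CC[C@H]2[C@](C)(CCC[C@]2(C)C=O)[C@H]1CCC1(C)OCCO1
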